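If each flask's isomer of the product can be written as a fixed burst plus a fixed slice of the target, the share asked for follows from how much target is made, and that was the point of this meeting.

in all of them: free catalyst 0.34 mM

| charge | starting material | other conformer | remark | time |
|---|---|---|---|---|
| grey | 12 mM (fed, over 12 h) | 5 mM | run made earlier |  |
| green | 25 mM (fed, over 12 h) | 5 mM | run made earlier |  |
| ash | 10 mM | 5.00 mM | everything together at the start | 2.5 d |
| larch | 20 mM (fed, over 12 h) | 5.00 mM |  | 2.5 d |

- grey (time / h: target / %, isomer of the product / %): 2.50: 2.8, 2.1; 6.00: 9.6, 2.5; 12.0: 23.2, 2.4; 20.0: 37.6, 3.4; 25.0: 43.0, 4.9; 30.0: 47.0, 4.0; 40.0: 50.6, 4.1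
- green (time / h: target / %, isomer of the product / %): 3.00: 3.7, 0.5; 5.00: 5.6, 1.6; 8.00: 12.0, 1.8; 12.0: 20.3, 1.8; 20.0: 34.5, 3.0; 30.0: 40.3, 3.6; 40.0: 41.6, 4.5

(scatter of a reading: 0.5 percentage points)

- in a conversion other conformer counts as not yet reacted
- the share counts what is present at the end, not what went on to other products
- percentages count the whole charge, also what has not yet gone in

1. which one finishes higher in share of target in all that became target or isomer of the product ("neither" within 2 percentage points) (ash / larch / neither)
2. share of target in all that became target or isomer of the product, ash
3. share of target in all that became target or isomer of the product, larch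

I took the minutes and proposed turning the percentages into mM of the whole charge, 17.0 mM in grey and 30.0 mM in green. The 7 readings up to the end of the feed sum to 18.5 mM of target and 2.90 mM of isomer. The 7 later ones sum to 65.2 mM and 6.12 mM.

I therefore argued for freezing a straight line, Q = b + sP, with Q the isomer and P the target in mM. Here s, the isomer gained per target gained, a selectivity in the usual word, reads 0.0689, and the burst b reads 0.232 mM. Both are readings and carry the scatter.

For the end target I took the last readings, at 40.0 h, as the end and drew a straight line in the charge between grey and green. That gave 11.0 mM for larch and, as an unproven stretch to an unfed flask, 8.01 mM for ash. I assumed the same burst in both, and it is a larger part of ash's target than of larch's. My shares were 91.1 % for ash and 91.7 % for larch, a gap smaller than the margin, so I said neither.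

The forecaster disagreed and put ash at 93.5 % and larch at 91 %, answering ash, on this ground: “If the burst comes from the other conformer meeting starved catalyst, starting material present from the outset should suppress it”.

The flasks give 91.4 % for ash and 92.2 % for larch, so the answer is neither.

    starting material ⇌ other conformer (K = 0.0160, k = 8.00 × 10⁻⁴ min⁻¹)
    free catalyst + target → spent catalyst (k = 0.140 L mol⁻¹ min⁻¹)
    starting material + free catalyst → free catalyst + target (k = 2.00 L mol⁻¹ min⁻¹)
    other conformer ⇌ dormant form (K = 98.0, k = 1.30 × 10⁻⁴ min⁻¹)
    free catalyst + other conformer → free catalyst + isomer of the product (k = 8.00 L mol⁻¹ min⁻¹)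

In larch at 0.540 d, free catalyst has a half-life of 0.58 d by its step with target, shorter than the 2.5 d allowed. At 2.50 d free catalyst in larch stands at 1.23 % of its charge and spent catalyst at 98.8 %, with starting material still 47.1 % of the starting material and other conformer charged together. On larch's final target, 11.6 mM, the line gives a share of 91.8 %. A flask like larch but charged with 80 mM of starting material ends at 93.3 %, and on its 23.3 mM of target the line gives 92.7 %.

The runs stem from a simulated flask for substances that don't exist, and the scatter is random.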